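## Analysis of the target

The target is a linear B-type proanthocyanidin tetramer: four 2-arylchroman (flavan-3-ol) units joined by three C4→C8 bonds. From the top these are an epigallocatechin (unit 1), a second epigallocatechin (unit 2), an epigallocatechin 3-O-gallate (unit 3) and a terminal epicatechin (unit 4). There are eleven stereocentres. C2 and C3 of all four units are (2R,3R), with the C2 aryl group and the C3 oxygen cis on ring C, and C4 of units 1–3 carries the next unit trans to the C3 oxygen (4β). The sensitive parts are the phloroglucinol-type rings A (strongly nucleophilic, easily oxidised, and the reason the interflavan bonds ionise under acid), the pyrogallol and catechol rings B (autoxidation; base opens ring C and epimerises C2 in the free phenols) and the single galloyl ester, which base removes or shifts. The difficulty is that three nearly identical extension units must each be made 2,3-cis with an oxidised C4, three interflavan bonds must each be formed at C8 with 4β configuration, and one gallate must sit on O3 of unit 3 alone while three other C3 hydroxyls stay free. The strategy rests on the O1–C8a aryl ether bond of ring C of the extension units and on the cis relation of the C2 aryl group and the C3 oxygen. A C2–C3–C4 chain with three syn oxygens (threo at C2/C3) becomes the 2,3-cis-3,4-trans flavan if O1–C8a is formed with the C2–O bond intact, whereas displacement at C2 would give the 2,3-trans series. C3 and C4 with their oxygens map onto the two carbinol carbons of L-tartaric acid; C4 later becomes a cation, so only the C3 centre of the pool has to survive.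

## Retrosynthetic reasoning

**Global deprotection.** All 22 phenolic oxygens of 25 are masked as benzyl ethers in 24 and released in one neutral hydrogenolysis. Cutting here, and not at a C–C bond, keeps the air- and base-sensitive free polyphenol for the last flask. The three secondary alcohols of units 1, 2 and 4 need no protection, and the gallate of unit 3 is already present as its tribenzyl ether.

**Upper interflavan bonds.** The bonds C4(unit 1)–C8(unit 2) and C4(unit 2)–C8(unit 3) are cut, leading from 24 to trimer 23 and from 23 to dimer 22, each time releasing the same monomeric donor 17. These bonds are chosen because C4 is benzylic to a phloroglucinol-type ring and ionises readily, while C8 of a benzylated flavan is its most nucleophilic aromatic position. The forward reaction is a Friedel–Crafts alkylation that must be C8-selective and must place the incoming unit trans to the C3 oxygen; attack anti to the cis C2/C3 substituents provides this. Growing from the bottom means the nucleophile always offers its newest, least hindered ring A.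

**Lowest interflavan bond and the gallate.** Dimer 22 is cut in the same way into the galloylated donor 19 and the nucleophile 21, the tetrabenzyl ether of purchased 20. The gallate is disconnected at its ester bond on the monomer, so 19 comes from 17 and acid 18. Acylating before the first coupling means O3 of unit 3 is the only hydroxyl present when the ester is made, and the ester then assists the 4β outcome by neighbouring-group participation. One donor, 17, therefore serves units 1, 2 and 3.

**Leaving group at C4 and free O3.** Donor 17 needs a free O3 and an alkoxy leaving group on C4. Both are traced back to the acetal groups of 16: the acidic alcoholysis that frees O3 also exchanges the acetal on the benzylic C4 for a simple alkoxy group. Benzyl ethers on O3 and O4 would be the simplest protection for the ring closure, but then O3 of unit 3 could never be told apart from the phenolic ethers. The methoxymethyl pair leaves the key step unchanged and makes the gallate possible.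

**Ring C (key disconnection).** Ring C of 16 is cut at O1–C8a, giving the open chain 15 with a free C2 hydroxyl and an aryl bromide ortho to the chain on ring A. This bond is chosen, and not O1–C2, because it is the only bond of ring C that can be closed without touching a stereocentre. The C2–O bond stays intact, so the syn (threo) relation of the C2 and C3 oxygens in 15 becomes the cis relation in 16; displacement at the electron-rich benzylic C2 would invert it or ionise it. The forward reaction must form an aryl–oxygen bond from a secondary benzylic alkoxide without epimerisation or elimination. Copper catalysis with a carbonate base does this, and with O3 and O4 etherified only the six-membered ring can form.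

**C2 stereocentre.** The carbinol of 15 is taken back to ketone 14, and 14 to Weinreb amide 11 and the ring B Grignard reagent 13 (from bromide 12). The C2–aryl bond is made by acylation and not by addition to an aldehyde because the ketone lets hydride set the new centre under non-chelation control from the adjacent C3 oxygen, which gives the required syn isomer. Addition of an aryl metal to the corresponding aldehyde under the same control would give the anti isomer.

**Protecting groups on O3 and O4.** Amide 11 comes from ester 10, and the two methoxymethyl ethers of 10 from diol 9 and acetonide 8. The acetonide cannot be kept for the ring closure: O3 and O4 end up trans on ring C, and a dioxolane fused trans to the half-chair pyran ring is too strained to form. The exchange is placed at the ester stage, before the acid-sensitive C2 carbinol exists and while only one benzylic position is present.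

**Ring A–C4 bond.** In 8 the bond between the future C4 and ring A is cut. That carbon is a carboxyl-bearing carbinol carbon in half-acid 4, so the bond is made by decarboxylative arylation of the redox-active ester 5 with zinc reagent 7. The dioxolanyl radical is captured trans to the neighbouring ester, and the configuration at this carbon does not matter in the end because it becomes the C4 cation. Ring A must carry the chain between a bromine and a benzyloxy group, with the second benzyloxy group para to the chain. Metalating the bromine-bearing carbon of 1 and brominating afterwards would put both benzyloxy groups meta to the chain. The bromine of 1 is therefore kept as the handle for the key step, and the metal is placed on the neighbouring carbon through iodide 2 and magnesium reagent 6. Half-acid 4 is the mono-saponification product of the C2-symmetric diester 3 from the L-tartrate pool, which supplies C3 and C4 with their oxygens, one carboxyl carbon as C2 and the other as the departing CO2.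

## Alternatives that were turned down

**Alternative 1:** Ring A of unit 4 is disconnected (C8–C8a, C6–C7 and, in the electrocyclic step, C4a–C8a), so the unit 3–unit 4 bond enters the annulation as the C4–alkyne bond of the siloxyalkyne A2.
- Forward key step: A2 and the cyclobutenone A3 are heated. A3 opens to a vinylketene, which adds [2+2] to the ynol ether; a second 4π opening and a 6π closure give the phenol A1 (Danheiser benzannulation).
- For: the interflavan bond to unit 4 is fixed at C8 by construction, not by a C6/C8 competition, and the three oxygens of the new ring A emerge differentiated (free O1, silyl O7, benzyl O5). On regiochemical certainty for this one link it is stronger than the chosen route.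
- Against: A2 needs a 4β-alkynyl flavan carrying a thermally fragile silyl ynol ether on a doubly activated benzylic carbon, and A3 needs its own stereodefined side chain. A1 is still an open chain whose ring C must be closed by displacement at the electron-rich benzylic C2 with inversion, a step prone to leak through a cation.
- Comparison: it solves one of three interflavan bonds at the price of two further multistep fragments, and units 1 and 2 still need Friedel–Crafts coupling. The chosen route gives up the built-in regiocontrol but makes all three links with one donor type, buys unit 4 as 20 and never puts a leaving group on C2.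

**Alternative 2:** The cut is O1–C2 of unit 1, with the C3 oxygen delivered in the same event.
- Forward key step: in the 2-(α-mesyloxybenzyl)-2,3-dihydrobenzofuran A5 the ring oxygen displaces the mesylate to give an epoxonium ion across C2–C3. An external carboxylate opens it at C3, expanding the five-membered ring to ring C and giving A4.
- For: both inversions are stereospecific, so 2,3-cis follows from the configuration of A5. The C4–C8 bond is already in place, so no intermolecular coupling is needed for the unit 1–unit 2 link, and 3,4-trans is set in a dihydrobenzofuran, where it is easy. O3 arrives as an ester, differentiated from all other oxygens. On the stereochemical definition of C4 it is stronger than the chosen route.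
- Against: the first displacement occurs at a benzylic carbon of a trioxygenated ring B, which must be detuned with three pivalates to stop ionisation. The epoxonium ion can also open at the benzylic C2, with return or loss of configuration. The pivalates and the acetate must later be cleaved by base or hydride in a molecule that has to keep the gallate of unit 3. Each extension unit needs its own dihydrobenzofuran synthesis on a growing oligomer.
- Comparison: the chosen ring closure breaks no bond to a stereocentre, needs only benzyl and acetal protection that fits the final hydrogenolysis, and one monomer serves three times.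

**Alternative 3:** Ring C of unit 3 is cut at O1–C2 and C3–C4, a hetero-Diels–Alder disconnection.
- Forward key step: acid ionises the carbinol A8 to an ortho-quinone methide attached to C8 of unit 4, and the (Z)-enol ester A7 adds across O1 and C4 to give A6.
- For: it is the most convergent of the four ideas. Ring C, the interflavan bond and the gallate arrive in one step, and the Z geometry translates into 2,3-cis. In step economy for the unit 3–unit 4 half it is clearly stronger than the chosen route.
- Against: the only stereocentres present are those of unit 4, remote from the reacting diene, so the face of addition (absolute configuration at C2, C3 and C4 of unit 3) is uncontrolled, and endo/exo selectivity decides 3,4-trans versus cis. A7 is a weak, 1,2-disubstituted dienophile in which the acyloxy and aryl groups polarise the double bond in opposite directions, so orientation is not assured. A (Z)-enol gallate is not trivially made or kept. Units 1 and 2 carry no gallate and are not served.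
- Comparison: the chosen route is longer for unit 3 but derives every stereocentre of the extension units from L-tartrate or from substrate control next to it, and uses the same donor for units 1, 2 and 3.

Key step: step 9

## Route

Assumption: 1, 12, 18, (−)-epicatechin 20 and 3 (the acetonide of dimethyl L-tartrate, the commercial form of L-(+)-tartaric acid) are purchased.

Assumption: C4 of 17 and 19 is drawn trans to the C3 oxygen; this centre is lost on ionisation, so its epimer would behave identically.

Step 1
Reactants: 1 1,3-bis(benzyloxy)-5-bromobenzene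
Product: 2 1,5-bis(benzyloxy)-3-bromo-2-iodobenzene
Conditions: NIS (1.05 equiv), TFA (cat.), MeCN, 0 °C → rt, dark
Reagents that add atoms: N-iodosuccinimide, O=C1CCC(=O)N1I
Why: Electrophilic aromatic iodination; the position ortho to bromine is para to one benzyloxy group and ortho to the other and is less crowded than the position between the two benzyloxy groups, the site that formylation and bromination of 3,5-dialkoxybromobenzenes also take. This puts the future C4a between the bromine (future C8a) and a benzyloxy group (future C5), so the ring A pattern is fixed before the C–C bond is made.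

Step 2
Reactants: 3 dimethyl (4R,5R)-2,2-dimethyl-1,3-dioxolane-4,5-dicarboxylate
Product: 4 (4R,5R)-5-(methoxycarbonyl)-2,2-dimethyl-1,3-dioxolane-4-carboxylic acid
Conditions: KOH (1.0 equiv), MeOH, 0 °C → rt; then cold 1 M HCl to pH 3
Reagents that add atoms: potassium hydroxide, [K+].[OH-]
Why: Mono-saponification of one of two homotopic esters of the C2-symmetric diester; either ester gives the same half-acid, and one equivalent of base at low temperature should leave the trans dioxolane stereocentres untouched.

Step 3
Reactants: 4 (4R,5R)-5-(methoxycarbonyl)-2,2-dimethyl-1,3-dioxolane-4-carboxylic acid, 2 1,5-bis(benzyloxy)-3-bromo-2-iodobenzene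
Product: 8 methyl (4R,5S)-5-[2,4-bis(benzyloxy)-6-bromophenyl]-2,2-dimethyl-1,3-dioxolane-4-carboxylate, via tetrachlorophthalimidoyl ester 5 (not isolated), via arylmagnesium chloride 6 (not isolated), via arylzinc chloride 7 (not isolated)
Conditions: 4, N-hydroxytetrachlorophthalimide, DIC, CH2Cl2, rt; separately 2, iPrMgCl·LiCl, THF, −40 °C, then ZnCl2, −40 °C → rt; combine with NiCl2·glyme (20 mol%), 4,4'-di-tert-butyl-2,2'-bipyridine (40 mol%), THF/DMF, rt
Reagents that add atoms: none
Why: Nickel-catalysed decarboxylative Negishi-type arylation of a redox-active ester: an aryl nickel species reduces 5 by single-electron transfer, loss of CO2 gives the dioxolanyl radical, and this is captured anti to the neighbouring ester and coupled with the aryl group, so the trans dioxolane is kept. Iodine–magnesium exchange is selective over bromine at −40 °C, and transmetalation to zinc before warming prevents aryne formation from the ortho-bromo aryl metal.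

Step 4
Reactants: 8 methyl (4R,5S)-5-[2,4-bis(benzyloxy)-6-bromophenyl]-2,2-dimethyl-1,3-dioxolane-4-carboxylate
Product: 9 methyl (2R,3S)-3-[2,4-bis(benzyloxy)-6-bromophenyl]-2,3-dihydroxypropanoate
Conditions: AcOH/H2O (4:1), 50 °C
Reagents that add atoms: none
Why: Acid hydrolysis of the isopropylidene ketal, done here because the acetonide would have to become a trans-fused dioxolane on ring C and because no acid-sensitive C2 carbinol exists yet. Any epimerisation at the benzylic carbon is harmless, since this centre is ionised later.

Step 5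
Reactants: 9 methyl (2R,3S)-3-[2,4-bis(benzyloxy)-6-bromophenyl]-2,3-dihydroxypropanoate
Product: 10 methyl (2R,3S)-3-[2,4-bis(benzyloxy)-6-bromophenyl]-2,3-bis(methoxymethoxy)propanoate
Conditions: MOMCl (5 equiv), i-Pr2NEt (8 equiv), Bu4NI (cat.), CH2Cl2, 0 °C → 40 °C
Reagents that add atoms: chloromethyl methyl ether, COCCl
Why: O-Alkylation of both hydroxyls with an α-chloro ether under amine base, mild enough to avoid retro-aldol cleavage of the β-hydroxy ester. Methoxymethyl ethers survive organomagnesium, hydride and copper/carbonate conditions and, unlike benzyl ethers, can later be removed in the presence of the benzyl ethers to free O3.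

Step 6
Reactants: 10 methyl (2R,3S)-3-[2,4-bis(benzyloxy)-6-bromophenyl]-2,3-bis(methoxymethoxy)propanoate
Product: 11 (2R,3S)-3-[2,4-bis(benzyloxy)-6-bromophenyl]-N-methoxy-2,3-bis(methoxymethoxy)-N-methylpropanamide
Conditions: MeNH(OMe)·HCl (2 equiv), i-PrMgCl (4 equiv), THF, −20 °C → 0 °C
Reagents that add atoms: N,O-dimethylhydroxylamine hydrochloride, CNOC.Cl
Why: Aminolysis of the methyl ester by the chloromagnesium amide (Weinreb amide formation); at this temperature the α-alkoxy stereocentre should not epimerise and the electron-rich aryl bromide should not exchange with i-PrMgCl.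

Step 7
Reactants: 11 (2R,3S)-3-[2,4-bis(benzyloxy)-6-bromophenyl]-N-methoxy-2,3-bis(methoxymethoxy)-N-methylpropanamide, 12 1,2,3-tris(benzyloxy)-5-bromobenzene
Product: 14 (2R,3S)-3-[2,4-bis(benzyloxy)-6-bromophenyl]-2,3-bis(methoxymethoxy)-1-[3,4,5-tris(benzyloxy)phenyl]propan-1-one, via aryl Grignard reagent 13 (not isolated)
Conditions: 12, Mg turnings, I2 (cat.), THF, 50 °C; then 11, THF, 0 °C → rt; aq NH4Cl
Reagents that add atoms: none
Why: Weinreb ketone synthesis: the aryl Grignard reagent adds once and the chelated tetrahedral intermediate collapses to the ketone only on work-up. An aryl magnesium reagent, unlike an aryl lithium, does not exchange with the aryl bromide of 11 at 0 °C.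

Step 8
Reactants: 14 (2R,3S)-3-[2,4-bis(benzyloxy)-6-bromophenyl]-2,3-bis(methoxymethoxy)-1-[3,4,5-tris(benzyloxy)phenyl]propan-1-one
Product: 15 (1R,2S,3S)-3-[2,4-bis(benzyloxy)-6-bromophenyl]-2,3-bis(methoxymethoxy)-1-[3,4,5-tris(benzyloxy)phenyl]propan-1-ol
Conditions: K[(s-Bu)3BH] (1.5 equiv), THF, −78 °C; aq NH4Cl
Reagents that add atoms: none
Why: Felkin–Anh (non-chelation) reduction by a bulky, weakly coordinating trialkylborohydride: the α C–O bond stands anti to the incoming hydride, which passes the α-hydrogen, giving the 1,2-syn (threo) carbinol with 1R configuration. This sets the future C2 relative to the tartrate-derived C3.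

Step 9
Reactants: 15 (1R,2S,3S)-3-[2,4-bis(benzyloxy)-6-bromophenyl]-2,3-bis(methoxymethoxy)-1-[3,4,5-tris(benzyloxy)phenyl]propan-1-ol
Product: 16 (2R,3S,4S)-5,7-bis(benzyloxy)-3,4-bis(methoxymethoxy)-2-[3,4,5-tris(benzyloxy)phenyl]chromane
Conditions: CuI (20 mol%), 3,4,7,8-tetramethyl-1,10-phenanthroline (40 mol%), Cs2CO3 (2 equiv), toluene, 110 °C, argon
Reagents that add atoms: none
Why: Cs2CO3 deprotonates the only free hydroxyl, and the phenanthroline-bound monovalent copper alkoxide holds the metal next to the ortho C–Br bond. Oxidative addition gives a seven-membered aryl(alkoxo) trivalent copper metallacycle, and C–O reductive elimination forms O1–C8a and returns monovalent copper. The closest known reaction type is the Ullmann-type copper-catalysed intramolecular O-arylation of secondary alcohols with aryl bromides, which gives chromans and 2-arylchromans. Ring C closes as a six-membered ring by bond formation at the aromatic carbon (formally 6-exo-trig); the bromine is meta to both benzyloxy groups, so the C–Br bond is not deactivated by their resonance donation. No stereocentre is created: the C2–O, C3–O and C4–O bonds are never broken, so the 1,2-syn relation of 15 becomes the 2,3-cis relation of 16 with retention at C2. The step needs chemoselectivity for the six-membered ether, which the substrate secures because O3 and O4 are methoxymethyl ethers, so no five-membered dihydrobenzofuran can form and no acyl or silyl group can migrate to the alkoxide. It also needs the alkoxide to survive: there is no acidifying group for β-elimination of the C3 ether, and exclusion of air suppresses copper-mediated oxidation of the benzylic alkoxide.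

Step 10
Reactants: 16 (2R,3S,4S)-5,7-bis(benzyloxy)-3,4-bis(methoxymethoxy)-2-[3,4,5-tris(benzyloxy)phenyl]chromane
Product: 17 (2R,3R,4S)-5,7-bis(benzyloxy)-4-methoxy-2-[3,4,5-tris(benzyloxy)phenyl]chroman-3-ol
Conditions: HCl (0.1 M) in MeOH/CH2Cl2 (4:1), 0.01 M in 16, rt → 35 °C; then NaHCO3
Reagents that add atoms: methanol, CO
Why: Acid-catalysed acetal exchange: the O3 methoxymethyl group is transferred to the solvent, and the O4 acetal on the doubly activated benzylic carbon is exchanged through the C4 cation for a methoxy group, the leaving group for the couplings. High dilution in the nucleophilic solvent should keep the cation from being captured by ring A of a second molecule; methanol adds anti to the C3 substituent.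

Step 11
Reactants: 17 (2R,3R,4S)-5,7-bis(benzyloxy)-4-methoxy-2-[3,4,5-tris(benzyloxy)phenyl]chroman-3-ol, 18 3,4,5-tris(benzyloxy)benzoic acid
Product: 19 (2R,3R,4S)-5,7-bis(benzyloxy)-4-methoxy-2-[3,4,5-tris(benzyloxy)phenyl]chroman-3-yl 3,4,5-tris(benzyloxy)benzoate
Conditions: EDC·HCl (2 equiv), DMAP (1 equiv), CH2Cl2, rt
Reagents that add atoms: none
Why: Steglich esterification of the axial 3-hydroxyl; the conditions are basic, so the acid-labile 4-methoxy group is safe. This is the only point at which unit 3 is differentiated from units 1 and 2.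

Step 12
Reactants: 20 (−)-epicatechin
Product: 21 (2R,3R)-5,7-bis(benzyloxy)-2-[3,4-bis(benzyloxy)phenyl]chroman-3-ol
Conditions: BnBr (4.4 equiv), K2CO3 (5 equiv), DMF, 0 °C → rt, argon
Reagents that add atoms: benzyl bromide, BrCc1ccccc1
Why: Williamson etherification of the four phenols with a weak base; the secondary 3-hydroxyl is not alkylated by carbonate, and low temperature under argon limits base-induced C2 epimerisation and oxidation.

Step 13
Reactants: 19 (2R,3R,4S)-5,7-bis(benzyloxy)-4-methoxy-2-[3,4,5-tris(benzyloxy)phenyl]chroman-3-yl 3,4,5-tris(benzyloxy)benzoate, 21 (2R,3R)-5,7-bis(benzyloxy)-2-[3,4-bis(benzyloxy)phenyl]chroman-3-ol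
Product: 22 protected dimer, 3-O-[3,4,5-tris(benzyloxy)benzoyl]-5,7,3',4',5'-penta-O-benzyl-epigallocatechin-(4β→8)-5,7,3',4'-tetra-O-benzyl-epicatechin
Conditions: 21 (3 equiv), TMSOTf (0.3 equiv), CH2Cl2, −78 °C → −40 °C; Et3N quench
Reagents that add atoms: none
Why: Lewis-acid-promoted Friedel–Crafts alkylation: ionisation of the 4-methoxy group gives the C4 benzylic cation, stabilised by ring A and bridged by the 3-O-acyl group, and the arene attacks from the face opposite to the C3 ester and C2 aryl group, so the new C4 centre is 3,4-trans (4β). C8 of 21 is the preferred site (C6 lies between two benzyloxy groups), and the excess of 21 suppresses self-condensation of 19.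

Step 14
Reactants: 17 (2R,3R,4S)-5,7-bis(benzyloxy)-4-methoxy-2-[3,4,5-tris(benzyloxy)phenyl]chroman-3-ol, 22 protected dimer
Product: 23 protected trimer, 5,7,3',4',5'-penta-O-benzyl-epigallocatechin-(4β→8)-[3-O-(3,4,5-tris(benzyloxy)benzoyl)-5,7,3',4',5'-penta-O-benzyl-epigallocatechin]-(4β→8)-5,7,3',4'-tetra-O-benzyl-epicatechin
Conditions: 22 (2 equiv), TiCl4 (2 equiv), CH2Cl2/THF (9:1), 0 °C, slow addition of 17; aq NaHCO3
Reagents that add atoms: none
Why: The same Friedel–Crafts coupling with the 3-hydroxy donor, a combination for which TiCl4 in the presence of THF is an established promoter. The most nucleophilic and accessible site of 22 is C8 of its upper unit (unit 3), and attack anti to the cis C2/C3 substituents again gives 4β; slow addition of 17 to an excess of 22 limits donor self-condensation.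

Step 15
Reactants: 17 (2R,3R,4S)-5,7-bis(benzyloxy)-4-methoxy-2-[3,4,5-tris(benzyloxy)phenyl]chroman-3-ol, 23 protected trimer
Product: 24 protected tetramer, per-O-benzyl ether of the target at all 22 phenolic oxygens
Conditions: 23 (2 equiv), TiCl4 (2 equiv), CH2Cl2/THF (9:1), 0 °C, slow addition of 17; aq NaHCO3
Reagents that add atoms: none
Why: A repeat of step 14: the newest ring A (unit 2) of 23 carries the only unsubstituted C8 position, so the Friedel–Crafts alkylation should extend the chain there with 4β configuration.

Step 16
Reactants: 24 protected tetramer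
Product: 25 CNP0305998.1
Conditions: H2 (1 atm), Pd(OH)2/C, THF/MeOH/H2O, rt
Reagents that add atoms: none
Why: Hydrogenolysis of all 22 benzyl ethers under neutral conditions; the gallate ester, the interflavan bonds and the cyclic benzylic ethers at C2 should be retained, and no base is present that could epimerise C2 or shift the ester.

## Compound list

1 | 1,3-bis(benzyloxy)-5-bromobenzene | Brc1cc(OCc9ccccc9)cc(OCc9ccccc9)c1 | starting material
2 | 1,5-bis(benzyloxy)-3-bromo-2-iodobenzene | Brc1cc(OCc9ccccc9)cc(OCc9ccccc9)c1I | intermediate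
3 | dimethyl (4R,5R)-2,2-dimethyl-1,3-dioxolane-4,5-dicarboxylate (dimethyl 2,3-O-isopropylidene-L-tartrate) | COC(=O)[C@@H]1OC(C)(C)O[C@H]1C(=O)OC | starting material
4 | (4R,5R)-5-(methoxycarbonyl)-2,2-dimethyl-1,3-dioxolane-4-carboxylic acid | COC(=O)[C@@H]1OC(C)(C)O[C@H]1C(O)=O | intermediate
5 | 4-methyl 5-(4,5,6,7-tetrachloro-1,3-dioxoisoindolin-2-yl) (4R,5R)-2,2-dimethyl-1,3-dioxolane-4,5-dicarboxylate | COC(=O)[C@@H]1OC(C)(C)O[C@H]1C(=O)ON1C(=O)c2c(Cl)c(Cl)c(Cl)c(Cl)c2C1=O | intermediate
6 | [2,4-bis(benzyloxy)-6-bromophenyl]magnesium chloride | Cl[Mg]c1c(Br)cc(OCc9ccccc9)cc1OCc9ccccc9 | intermediate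
7 | [2,4-bis(benzyloxy)-6-bromophenyl]zinc chloride | Cl[Zn]c1c(Br)cc(OCc9ccccc9)cc1OCc9ccccc9 | intermediate
8 | methyl (4R,5S)-5-[2,4-bis(benzyloxy)-6-bromophenyl]-2,2-dimethyl-1,3-dioxolane-4-carboxylate | COC(=O)[C@@H]1OC(C)(C)O[C@H]1c1c(Br)cc(OCc9ccccc9)cc1OCc9ccccc9 | intermediate
9 | methyl (2R,3S)-3-[2,4-bis(benzyloxy)-6-bromophenyl]-2,3-dihydroxypropanoate | COC(=O)[C@H](O)[C@@H](O)c1c(Br)cc(OCc9ccccc9)cc1OCc9ccccc9 | intermediate
10 | methyl (2R,3S)-3-[2,4-bis(benzyloxy)-6-bromophenyl]-2,3-bis(methoxymethoxy)propanoate | COC(=O)[C@H](OCOC)[C@@H](OCOC)c1c(Br)cc(OCc9ccccc9)cc1OCc9ccccc9 | intermediate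
11 | (2R,3S)-3-[2,4-bis(benzyloxy)-6-bromophenyl]-N-methoxy-2,3-bis(methoxymethoxy)-N-methylpropanamide | CON(C)C(=O)[C@H](OCOC)[C@@H](OCOC)c1c(Br)cc(OCc9ccccc9)cc1OCc9ccccc9 | intermediate
12 | 1,2,3-tris(benzyloxy)-5-bromobenzene | Brc1cc(OCc9ccccc9)c(OCc9ccccc9)c(OCc9ccccc9)c1 | starting material
13 | [3,4,5-tris(benzyloxy)phenyl]magnesium bromide | Br[Mg]c1cc(OCc9ccccc9)c(OCc9ccccc9)c(OCc9ccccc9)c1 | intermediate
14 | (2R,3S)-3-[2,4-bis(benzyloxy)-6-bromophenyl]-2,3-bis(methoxymethoxy)-1-[3,4,5-tris(benzyloxy)phenyl]propan-1-one | O=C(c1cc(OCc9ccccc9)c(OCc9ccccc9)c(OCc9ccccc9)c1)[C@H](OCOC)[C@@H](OCOC)c1c(Br)cc(OCc9ccccc9)cc1OCc9ccccc9 | intermediate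
15 | (1R,2S,3S)-3-[2,4-bis(benzyloxy)-6-bromophenyl]-2,3-bis(methoxymethoxy)-1-[3,4,5-tris(benzyloxy)phenyl]propan-1-ol (open-chain extension unit, precursor of the key step) | O[C@H](c1cc(OCc9ccccc9)c(OCc9ccccc9)c(OCc9ccccc9)c1)[C@H](OCOC)[C@@H](OCOC)c1c(Br)cc(OCc9ccccc9)cc1OCc9ccccc9 | intermediate
16 | (2R,3S,4S)-5,7-bis(benzyloxy)-3,4-bis(methoxymethoxy)-2-[3,4,5-tris(benzyloxy)phenyl]chromane (2,3-cis-3,4-trans; product of the key step) | COCO[C@H]1c2c(OCc9ccccc9)cc(OCc9ccccc9)cc2O[C@H](c2cc(OCc9ccccc9)c(OCc9ccccc9)c(OCc9ccccc9)c2)[C@@H]1OCOC | intermediate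
17 | (2R,3R,4S)-5,7-bis(benzyloxy)-4-methoxy-2-[3,4,5-tris(benzyloxy)phenyl]chroman-3-ol (C4 donor for units 1 and 2) | CO[C@H]1c2c(OCc9ccccc9)cc(OCc9ccccc9)cc2O[C@H](c2cc(OCc9ccccc9)c(OCc9ccccc9)c(OCc9ccccc9)c2)[C@@H]1O | intermediate
18 | 3,4,5-tris(benzyloxy)benzoic acid | OC(=O)c1cc(OCc9ccccc9)c(OCc9ccccc9)c(OCc9ccccc9)c1 | starting material
19 | (2R,3R,4S)-5,7-bis(benzyloxy)-4-methoxy-2-[3,4,5-tris(benzyloxy)phenyl]chroman-3-yl 3,4,5-tris(benzyloxy)benzoate (C4 donor for unit 3) | CO[C@H]1c2c(OCc9ccccc9)cc(OCc9ccccc9)cc2O[C@H](c2cc(OCc9ccccc9)c(OCc9ccccc9)c(OCc9ccccc9)c2)[C@@H]1OC(=O)c1cc(OCc9ccccc9)c(OCc9ccccc9)c(OCc9ccccc9)c1 | intermediate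
20 | (−)-epicatechin, (2R,3R)-2-(3,4-dihydroxyphenyl)chromane-3,5,7-triol | O[C@@H]1Cc2c(O)cc(O)cc2O[C@@H]1c1ccc(O)c(O)c1 | starting material
21 | (2R,3R)-5,7-bis(benzyloxy)-2-[3,4-bis(benzyloxy)phenyl]chroman-3-ol | O[C@@H]1Cc2c(OCc9ccccc9)cc(OCc9ccccc9)cc2O[C@@H]1c1ccc(OCc9ccccc9)c(OCc9ccccc9)c1 | intermediate
22 | protected dimer: 3-O-[3,4,5-tris(benzyloxy)benzoyl]-5,7,3',4',5'-penta-O-benzyl-epigallocatechin-(4β→8)-5,7,3',4'-tetra-O-benzyl-epicatechin | O=C(O[C@@H]1[C@@H](c2c(OCc9ccccc9)cc(OCc9ccccc9)c3c2O[C@H](c2ccc(OCc9ccccc9)c(OCc9ccccc9)c2)[C@H](O)C3)c2c(OCc9ccccc9)cc(OCc9ccccc9)cc2O[C@@H]1c1cc(OCc9ccccc9)c(OCc9ccccc9)c(OCc9ccccc9)c1)c1cc(OCc9ccccc9)c(OCc9ccccc9)c(OCc9ccccc9)c1 | intermediate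
23 | protected trimer: 5,7,3',4',5'-penta-O-benzyl-epigallocatechin-(4β→8)-[3-O-(3,4,5-tris(benzyloxy)benzoyl)-5,7,3',4',5'-penta-O-benzyl-epigallocatechin]-(4β→8)-5,7,3',4'-tetra-O-benzyl-epicatechin | O=C(O[C@@H]1[C@@H](c2c(OCc9ccccc9)cc(OCc9ccccc9)c3c2O[C@H](c2ccc(OCc9ccccc9)c(OCc9ccccc9)c2)[C@H](O)C3)c2c(OCc9ccccc9)cc(OCc9ccccc9)c([C@H]3c4c(OCc9ccccc9)cc(OCc9ccccc9)cc4O[C@H](c4cc(OCc9ccccc9)c(OCc9ccccc9)c(OCc9ccccc9)c4)[C@@H]3O)c2O[C@@H]1c1cc(OCc9ccccc9)c(OCc9ccccc9)c(OCc9ccccc9)c1)c1cc(OCc9ccccc9)c(OCc9ccccc9)c(OCc9ccccc9)c1 | intermediate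
24 | protected tetramer: the target with all 22 phenolic oxygens as benzyl ethers | O=C(O[C@@H]1[C@@H](c2c(OCc9ccccc9)cc(OCc9ccccc9)c3c2O[C@H](c2ccc(OCc9ccccc9)c(OCc9ccccc9)c2)[C@H](O)C3)c2c(OCc9ccccc9)cc(OCc9ccccc9)c([C@H]3c4c(OCc9ccccc9)cc(OCc9ccccc9)c([C@H]5c6c(OCc9ccccc9)cc(OCc9ccccc9)cc6O[C@H](c6cc(OCc9ccccc9)c(OCc9ccccc9)c(OCc9ccccc9)c6)[C@@H]5O)c4O[C@H](c4cc(OCc9ccccc9)c(OCc9ccccc9)c(OCc9ccccc9)c4)[C@@H]3O)c2O[C@@H]1c1cc(OCc9ccccc9)c(OCc9ccccc9)c(OCc9ccccc9)c1)c1cc(OCc9ccccc9)c(OCc9ccccc9)c(OCc9ccccc9)c1 | intermediate
25 | CNP0305998.1 | O=C(O[C@@H]1[C@@H](c2c(O)cc(O)c3c2O[C@H](c2ccc(O)c(O)c2)[C@H](O)C3)c2c(O)cc(O)c([C@H]3c4c(O)cc(O)c([C@H]5c6c(O)cc(O)cc6O[C@H](c6cc(O)c(O)c(O)c6)[C@@H]5O)c4O[C@H](c4cc(O)c(O)c(O)c4)[C@@H]3O)c2O[C@@H]1c1cc(O)c(O)c(O)c1)c1cc(O)c(O)c(O)c1 | target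

## Step count and least certain steps

Total: 16 steps. Longest linear sequence: 14 steps (3 → 4 → 8 → 9 → 10 → 11 → 14 → 15 → 16 → 17 → 19 → 22 → 23 → 24 → 25; steps 2–11 and 13–16).

**Step 9 (key step).** Oxidative addition at the C–Br bond, which is flanked by the branched chain, may be slow. Hydrodebromination and oxidation of the benzylic alkoxide by β-hydride loss from copper could then compete, and prolonged heating with carbonate could erode the C2 configuration. Fallback, setting out from ketone 14 and forming O1–C2 instead of O1–C8a: chelation-controlled reduction with Zn(BH4)2 gives the 1,2-anti (1S) carbinol F1. Miyaura borylation (PdCl2(dppf), bis(pinacolato)diboron, KOAc, dioxane) converts the bromide into the pinacol boronate F2, and oxidation with NaBO3·4H2O gives the phenol F3. Mitsunobu cyclisation (PPh3, DIAD, THF) then lets the phenol displace the activated C2 hydroxyl with inversion, and the route is rejoined at 16.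

**Step 3.** The aryl group on nickel carries two ortho substituents, so transmetalation and radical capture may be slow, giving reduction of the radical or dimerisation. Insertion of low-valent nickel into the aryl bromide of 7 or 8 would lead to oligomerisation. Fallback, setting out from half-acid 4 and using a polar instead of a radical C–C bond formation: oxidative decarboxylation with Pb(OAc)4 gives the anomeric acetate F4. A BF3·OEt2-promoted Friedel–Crafts arylation with bromoarene 1, which reacts ortho to bromine and para to a benzyloxy group and adds anti to the ester, rejoins the route at 8.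

**Step 8.** Chelation of the counter-ion by the α- and β-methoxymethoxy groups may override non-chelation control, eroding or reversing facial selectivity. Fallback, setting out from ester 10 and setting the centre by C–C instead of C–H bond formation: i-Bu2AlH at −78 °C gives the aldehyde F5. Addition of Grignard reagent 13 in CH2Cl2 with MgBr2·OEt2 proceeds through the Cram chelate and delivers the aryl group syn to the α-oxygen, rejoining the route at 15.

**Step 10.** While the slower O3 acetal is being cleaved, the C4 cation is formed repeatedly and may be captured by ring A of a second molecule (self-condensation); stopping early leaves the O3 acetal in place. Fallback, setting out from 16: ZnBr2 and propane-1-thiol in CH2Cl2 cleave both acetals within minutes and trap C4 irreversibly as the thioether F6. AgBF4 in methanol with 2,6-di-tert-butylpyridine then replaces sulfur by methoxy without Brønsted acid and rejoins the route at 17.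

**Step 14 (and its repeat, step 15).** As the nucleophile grows, donor self-condensation, attack at C6 or at a lower unit, and acid-induced cleavage of interflavan bonds already formed become more likely. Fallback, a convergent 2+2 assembly with orthogonal activation, setting out from 17: BF3·OEt2 and phenylmethanethiol at −78 °C convert 17 into the 4-benzylsulfanyl compound F7. Used in excess as the nucleophile, F7 is coupled with 17 under TMSOTf at −78 °C; the thioether is inert to the hard Lewis acid, and the product is the unit 1–unit 2 dimer F8 carrying sulfur at C4 of its lower unit. Thiophilic activation of F8 with AgBF4 in the presence of dimer 22 gives 24 directly, bypassing 23.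

## Further compounds

F1 | step 9 | (1S,2S,3S)-3-[2,4-bis(benzyloxy)-6-bromophenyl]-2,3-bis(methoxymethoxy)-1-[3,4,5-tris(benzyloxy)phenyl]propan-1-ol (C1 epimer of 15) | O[C@@H](c1cc(OCc9ccccc9)c(OCc9ccccc9)c(OCc9ccccc9)c1)[C@H](OCOC)[C@@H](OCOC)c1c(Br)cc(OCc9ccccc9)cc1OCc9ccccc9
F2 | step 9 | (1S,2S,3S)-3-[2,4-bis(benzyloxy)-6-(4,4,5,5-tetramethyl-1,3,2-dioxaborolan-2-yl)phenyl]-2,3-bis(methoxymethoxy)-1-[3,4,5-tris(benzyloxy)phenyl]propan-1-ol | O[C@@H](c1cc(OCc9ccccc9)c(OCc9ccccc9)c(OCc9ccccc9)c1)[C@H](OCOC)[C@@H](OCOC)c1c(B2OC(C)(C)C(C)(C)O2)cc(OCc9ccccc9)cc1OCc9ccccc9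
F3 | step 9 | 3,5-bis(benzyloxy)-2-[(1S,2S,3S)-3-hydroxy-1,2-bis(methoxymethoxy)-3-[3,4,5-tris(benzyloxy)phenyl]propyl]phenol | O[C@@H](c1cc(OCc9ccccc9)c(OCc9ccccc9)c(OCc9ccccc9)c1)[C@H](OCOC)[C@@H](OCOC)c1c(O)cc(OCc9ccccc9)cc1OCc9ccccc9
F4 | step 3 | methyl (4R)-5-acetoxy-2,2-dimethyl-1,3-dioxolane-4-carboxylate (both C5 epimers) | COC(=O)[C@@H]1OC(C)(C)OC1OC(C)=O
F5 | step 8 | (2R,3S)-3-[2,4-bis(benzyloxy)-6-bromophenyl]-2,3-bis(methoxymethoxy)propanal | O=C[C@H](OCOC)[C@@H](OCOC)c1c(Br)cc(OCc9ccccc9)cc1OCc9ccccc9
F6 | step 10 | (2R,3S,4S)-5,7-bis(benzyloxy)-4-(propylsulfanyl)-2-[3,4,5-tris(benzyloxy)phenyl]chroman-3-ol | CCCS[C@H]1c2c(OCc9ccccc9)cc(OCc9ccccc9)cc2O[C@H](c2cc(OCc9ccccc9)c(OCc9ccccc9)c(OCc9ccccc9)c2)[C@@H]1O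
F7 | step 14 | (2R,3S,4S)-5,7-bis(benzyloxy)-4-(benzylsulfanyl)-2-[3,4,5-tris(benzyloxy)phenyl]chroman-3-ol | c1ccccc1CS[C@H]1c2c(OCc9ccccc9)cc(OCc9ccccc9)cc2O[C@H](c2cc(OCc9ccccc9)c(OCc9ccccc9)c(OCc9ccccc9)c2)[C@@H]1O
F8 | step 14 | 5,7,3',4',5'-penta-O-benzyl-epigallocatechin-(4β→8)-4β-(benzylsulfanyl)-5,7,3',4',5'-penta-O-benzyl-epigallocatechin | c1ccccc1CS[C@H]1c2c(OCc9ccccc9)cc(OCc9ccccc9)c([C@H]3c4c(OCc9ccccc9)cc(OCc9ccccc9)cc4O[C@H](c4cc(OCc9ccccc9)c(OCc9ccccc9)c(OCc9ccccc9)c4)[C@@H]3O)c2O[C@H](c2cc(OCc9ccccc9)c(OCc9ccccc9)c(OCc9ccccc9)c2)[C@@H]1O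
A1 | alternative 1 | unit 3 flavan carrying at C4 the new ring A of unit 4 (free C8a phenol, O7 triisopropylsilyl, O5 benzyl, open C2–C3–C4 chain) | Oc3c(C[C@@H](OCc8ccccc8)[C@@H](O[Si](CC)(CC)CC)c7ccc(OCc8ccccc8)c(OCc8ccccc8)c7)c(OCc8ccccc8)cc(O[Si](C(C)C)(C(C)C)C(C)C)c3[C@H]1c2c(OCc8ccccc8)cc(OCc8ccccc8)cc2O[C@H](c7cc(OCc8ccccc8)c(OCc8ccccc8)c(OCc8ccccc8)c7)[C@@H]1O[Si](C)(C)C(C)(C)C
A2 | alternative 1 | 4β-[(triisopropylsilyloxy)ethynyl]-3-O-(tert-butyldimethylsilyl)-5,7,3',4',5'-penta-O-benzyl-epigallocatechin | CC(C)[Si](C(C)C)(C(C)C)OC#C[C@H]1c2c(OCc8ccccc8)cc(OCc8ccccc8)cc2O[C@H](c7cc(OCc8ccccc8)c(OCc8ccccc8)c(OCc8ccccc8)c7)[C@@H]1O[Si](C)(C)C(C)(C)C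
A3 | alternative 1 | 3-(benzyloxy)-4-[2-(benzyloxy)-3-[3,4-bis(benzyloxy)phenyl]-3-(triethylsilyloxy)propyl]cyclobut-2-en-1-one | O=C1C=C(OCc8ccccc8)C1C[C@@H](OCc8ccccc8)[C@@H](O[Si](CC)(CC)CC)c7ccc(OCc8ccccc8)c(OCc8ccccc8)c7
A4 | alternative 2 | unit 1–unit 2 dimer with unit 1 as its 3-O-acetate and ring B tripivalate | C1c2c(OCc8ccccc8)cc(OCc8ccccc8)c([C@H]3c4c(OCc8ccccc8)cc(OCc8ccccc8)cc4O[C@H](c7cc(OC(=O)C(C)(C)C)c(OC(=O)C(C)(C)C)c(OC(=O)C(C)(C)C)c7)[C@@H]3OC(C)=O)c2O[C@H](c7cc(OCc8ccccc8)c(OCc8ccccc8)c(OCc8ccccc8)c7)[C@@H]1OCc8ccccc8
A5 | alternative 2 | 2-(α-mesyloxybenzyl)-2,3-dihydrobenzofuran precursor (ring B tripivalate) attached through its C3 to C8 of per-O-benzyl unit 2 | C1c2c(OCc8ccccc8)cc(OCc8ccccc8)c([C@H]3c4c(OCc8ccccc8)cc(OCc8ccccc8)cc4O[C@@H]3[C@@H](OS(C)(=O)=O)c7cc(OC(=O)C(C)(C)C)c(OC(=O)C(C)(C)C)c(OC(=O)C(C)(C)C)c7)c2O[C@H](c7cc(OCc8ccccc8)c(OCc8ccccc8)c(OCc8ccccc8)c7)[C@@H]1OCc8ccccc8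
A6 | alternative 3 | perbenzylated unit 3–unit 4 dimer (epigallocatechin gallate-(4β→8)-epicatechin) | O=C(O[C@@H]1[C@@H](c2c(OCc8ccccc8)cc(OCc8ccccc8)c3c2O[C@H](c7ccc(OCc8ccccc8)c(OCc8ccccc8)c7)[C@H](OCc8ccccc8)C3)c2c(OCc8ccccc8)cc(OCc8ccccc8)cc2O[C@@H]1c7cc(OCc8ccccc8)c(OCc8ccccc8)c(OCc8ccccc8)c7)c7cc(OCc8ccccc8)c(OCc8ccccc8)c(OCc8ccccc8)c7
A7 | alternative 3 | (Z)-2-[3,4,5-tris(benzyloxy)phenyl]ethenyl 3,4,5-tris(benzyloxy)benzoate | O=C(O/C=C\c7cc(OCc8ccccc8)c(OCc8ccccc8)c(OCc8ccccc8)c7)c7cc(OCc8ccccc8)c(OCc8ccccc8)c(OCc8ccccc8)c7
A8 | alternative 3 | penta-O-benzyl-epicatechin carrying at C8 a [2,4-bis(benzyloxy)-6-hydroxyphenyl](hydroxy)methyl group | OC(c1c(O)cc(OCc8ccccc8)cc1OCc8ccccc8)c2c(OCc8ccccc8)cc(OCc8ccccc8)c3c2O[C@H](c7ccc(OCc8ccccc8)c(OCc8ccccc8)c7)[C@H](OCc8ccccc8)C3
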